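**Plan**

1. Numbering used here: spiro carbon C6; ring B = C1 (CH2), C2 (CHBr), C3 (CMeCl), C4 (CH2), C5 (CHOH); ring A = C7 (CMe=), C8, C9, C10 (CBr=), C11 (CMe2).
2. Retrosynthesis cuts first C10–Br and one C11–CH3 (back to a C10 enone), then the ring B bond C1–C2 together with C3–Cl (key step), then the cyclopropane bonds C1–C6 and C1–C11, then C2–Br/C3–CH3 (alkyne), C4–C5 and C5–C6.
3. Forward: ring A is bought as 3-ethoxy-2-methylcyclohexenone; the side chain is grown on C6; the C1 methylene is added across C6=C11 as a cyclopropane; ring B then closes by C1–C2; the second C11 methyl and the bromodiene come last.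
4. Enabling feature: in the chair of ring B the C6–C11 bond, the C2–Br bond and the C3–Cl bond are all equatorial, so C11–C6–C1–C2, Br–C2–C3–C4 and C1–C2–C3–Cl are antiperiplanar. This is the imprint of an anti opening of a C1–C6–C11 cyclopropane (activated by the C10 carbonyl) by an E bromoalkene, with anti capture by chloride.
5. Stereochemistry: C5 from a catalyst-controlled propargylation; the C10 carbinol from CBS reduction, relayed to C6/C11 by hydroxyl-directed cyclopropanation; C2 and C3 from the key step; the C7 and C11 epimers converge when these carbons become trigonal or quaternary.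

Key step: step 10

Assumption: compound 1 is taken as a catalogue chemical (it is otherwise one condensation away from 2-methylcyclohexane-1,3-dione, also commercial); C7 is carried as a mixture of epimers from step 1 to step 12 and is written without a descriptor.

**Route**

Step 1
Reactants: 1 3-ethoxy-2-methylcyclohex-2-en-1-one
Product: 3 3-ethoxy-2,6-dimethylcyclohex-2-en-1-one (racemic), via lithium dienolate 2 (not isolated)
Conditions: LiN(iPr)2, THF, −78 °C; MeI, −78 → 0 °C
Reagents that add atoms: iodomethane, CI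
Why: Kinetic α′-deprotonation of the vinylogous ester and C-methylation (Stork–Danheiser alkylation) should place the future C7 methyl; its stereocentre is left racemic because it becomes trigonal in step 12.

Step 2
Reactants: 3 3-ethoxy-2,6-dimethylcyclohex-2-en-1-one; 4 vinylmagnesium bromide
Product: 6 2,4-dimethyl-3-vinylcyclohex-2-en-1-one (racemic), via magnesium alkoxide 5 (not isolated)
Conditions: CeCl3, THF, −78 → 0 °C; then 1 M HCl, rt
Reagents that add atoms: water, O
Why: 1,2-Addition to the vinylogous ester carbonyl followed by acid hydrolysis with allylic transposition (Stork–Danheiser enone transposition) should move the carbonyl to C10 and leave the vinyl group on C6.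

Step 3
Reactants: 6 2,4-dimethyl-3-vinylcyclohex-2-en-1-one
Product: 7 2,6-dimethyl-3-oxocyclohex-1-ene-1-carbaldehyde (racemic)
Conditions: OsO4 (2 mol %), NaIO4, 2,6-lutidine, dioxane/H2O, rt
Reagents that add atoms: osmium tetroxide, O=[Os](=O)(=O)=O; sodium periodate, [Na+].[O-][I](=O)(=O)=O
Why: Lemieux–Johnson cleavage should take the terminal vinyl group in preference to the tetrasubstituted enone alkene and unmask the C5 aldehyde.

Step 4
Reactants: 7 2,6-dimethyl-3-oxocyclohex-1-ene-1-carbaldehyde; 8 allenylboronic acid pinacol ester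
Product: 9 3-[(1S)-1-hydroxybut-3-yn-1-yl]-2,4-dimethylcyclohex-2-en-1-one (C4 epimers)
Conditions: (S)-TRIP [(S)-3,3′-bis(2,4,6-triisopropylphenyl)-1,1′-binaphthyl-2,2′-diyl hydrogen phosphate] (10 mol %), 4 Å MS, toluene, 0 °C; aqueous work-up
Reagents that add atoms: none
Why: Chiral phosphoric acid-catalysed propargylboration through a closed six-membered transition state should add to the aldehyde only and set C5 as S under catalyst control; the facial sense is assigned by analogy with aryl and alkenyl aldehydes, and the antipodal acid would be used if this hindered enal reverses it.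

Step 5
Reactants: 9 3-[(1S)-1-hydroxybut-3-yn-1-yl]-2,4-dimethylcyclohex-2-en-1-one
Product: 10 3-[(1S)-1-(tert-butyldimethylsilyloxy)but-3-yn-1-yl]-2,4-dimethylcyclohex-2-en-1-one
Conditions: TBSOTf, 2,6-lutidine, CH2Cl2, −78 °C
Reagents that add atoms: tert-butyldimethylsilyl triflate, CC(C)(C)[Si](C)(C)OS(=O)(=O)C(F)(F)F
Why: Silylation of the secondary alcohol at low temperature should outrun enol silylation of the ketone and gives the ether that later shields one face of C3.

Step 6
Reactants: 10 3-[(1S)-1-(tert-butyldimethylsilyloxy)but-3-yn-1-yl]-2,4-dimethylcyclohex-2-en-1-one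
Product: 11 (1R)-3-[(1S)-1-(tert-butyldimethylsilyloxy)but-3-yn-1-yl]-2,4-dimethylcyclohex-2-en-1-ol (C4 epimers)
Conditions: (S)-2-methyl-CBS-oxazaborolidine (20 mol %), catecholborane, toluene, −78 °C
Reagents that add atoms: none
Why: Corey–Bakshi–Shibata reduction should distinguish the α-substituted alkenyl flank from the CH2 flank of the ketone and set the R carbinol at C10 under reagent control, catecholborane leaving the alkyne untouched.

Step 7
Reactants: 11 (1R)-3-[(1S)-1-(tert-butyldimethylsilyloxy)but-3-yn-1-yl]-2,4-dimethylcyclohex-2-en-1-ol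
Product: 13 (1R)-3-[(1S,3E)-4-bromo-1-(tert-butyldimethylsilyloxy)-3-methylbut-3-en-1-yl]-2,4-dimethylcyclohex-2-en-1-ol, via alkenylalane 12 (not isolated)
Conditions: Me3Al, Cp2ZrCl2 (25 mol %), CH2Cl2, 0 °C → rt; then NBS, THF, −78 → −30 °C
Reagents that add atoms: trimethylaluminium, C[Al](C)C; N-bromosuccinimide, O=C1CCC(=O)N1Br
Why: Negishi zirconium-catalysed syn carboalumination of the terminal alkyne followed by bromodealumination with retention should give the E 1-bromo-2-methylalkene, the free hydroxyl being carried as its aluminium alkoxide.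

Step 8
Reactants: 13 (1R)-3-[(1S,3E)-4-bromo-1-(tert-butyldimethylsilyloxy)-3-methylbut-3-en-1-yl]-2,4-dimethylcyclohex-2-en-1-ol
Product: 14 (1S,2R,6R)-6-[(1S,3E)-4-bromo-1-(tert-butyldimethylsilyloxy)-3-methylbut-3-en-1-yl]-1,5-dimethylbicyclo[4.1.0]heptan-2-ol (cyclopropane CH2 cis to OH; C5 epimers)
Conditions: Et2Zn, CH2I2, CH2Cl2, 0 °C → rt
Reagents that add atoms: diiodomethane, ICI
Why: Hydroxyl-directed Simmons–Smith cyclopropanation should deliver the methylene to the face of the C6=C11 alkene syn to the C10 hydroxyl and so set C6 and C11, the bromoalkene being too electron-poor to compete.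

Step 9
Reactants: 14 the cyclopropyl carbinol of step 8
Product: 16 (1S,6R)-6-[(1S,3E)-4-bromo-1-(tert-butyldimethylsilyloxy)-3-methylbut-3-en-1-yl]-1,5-dimethylbicyclo[4.1.0]hept-3-en-2-one (C5 epimers), via cyclopropyl ketone 15 (not isolated)
Conditions: IBX (4 equiv), DMSO/fluorobenzene, rt → 75 °C
Reagents that add atoms: none
Why: IBX oxidation of the carbinol and, on warming, IBX dehydrogenation of the ketone toward its only enolisable side should give the cyclopropyl enone, the quaternary C11 stopping a second dehydrogenation.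

Step 10
Reactants: 16 the cyclopropyl enone of step 9
Product: 18 (2S,3S,5S,6R)-2-bromo-5-(tert-butyldimethylsilyloxy)-3-chloro-3,7,11-trimethylspiro[5.5]undec-8-en-10-one (C7 and C11 epimers), via titanium dienolate 17 (not isolated)
Conditions: TiCl4 (2 equiv), CH2Cl2, −78 → −45 °C; then aq. NaHCO3
Reagents that add atoms: titanium tetrachloride, Cl[Ti](Cl)(Cl)Cl
Why: Proposed new method: TiCl4 binds the C10 carbonyl; the external cyclopropane bond C1–C11, the one aligned with the carbonyl π system, is attacked at the methylene C1 by C2 of the E bromoalkene with inversion while C11 leaves as the titanium dienolate, and the tertiary β-bromo cation at C3 is captured by chloride from the chlorotitanate. The closest known reaction type is the Lewis acid-promoted cyclopropyl ketone-initiated cation–olefin cyclization, with chloride termination as in TiCl4- or SnCl4-mediated Prins and polyene cyclizations; new are the deactivated 1-bromoalkene as π-nucleophile and its attack at the bromine-bearing carbon. Ring B closes 6-endo with respect to both the C2=C3 alkene and the three-membered ring (C1 and C6 both become ring atoms, the breaking C1–C11 bond is exocyclic), the topology of the first ring closure of epoxide-initiated polyene cyclizations. C2 is controlled by the chair that backside opening enforces (C11 antiperiplanar to C2, hence C11 equatorial and C7 axial on ring B) together with the E geometry, which puts bromine equatorial; C3 is controlled by anti addition across the alkene (chloride enters equatorial, anti to C1), the axial face being shielded by the axial C5 silyl ether. The step needs attack at C1 and not at the quaternary C6 or by free chloride, and no ionization of the C5 ether: the tether reaches only C1 in a six-membered array, the C5 oxygen disfavours positive charge at C6, the cyclopropane is electron-poor, and low temperature keeps chloride opening slow.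

Step 11
Reactants: 18 the spirocyclic chloro bromo enone of step 10
Product: 20 (2S,3S,5S,6R)-2-bromo-5-(tert-butyldimethylsilyloxy)-3-chloro-3,7,11,11-tetramethylspiro[5.5]undec-8-en-10-one (C7 epimers), via lithium dienolate 19 (not isolated)
Conditions: LiN(iPr)2, THF, −78 °C; MeI, DMPU, −78 → −20 °C
Reagents that add atoms: iodomethane, CI
Why: Kinetic α′-deprotonation of the enone at C11 and C-methylation should complete the gem-dimethyl group, both C11 epimers giving the same enolate.

Step 12
Reactants: 20 the gem-dimethyl enone of step 11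
Product: 21 (2S,3S,5S,6R)-2,10-dibromo-5-(tert-butyldimethylsilyloxy)-3-chloro-3,7,11,11-tetramethylspiro[5.5]undeca-7,9-diene
Conditions: (COBr)2, 2,6-di-tert-butyl-4-methylpyridine, CH2Cl2, 0 °C → rt
Reagents that add atoms: oxalyl bromide, O=C(Br)C(=O)Br
Why: Conversion of an enone into a 1-bromo-1,3-diene with oxalyl bromide (the reaction that turns steroidal 4-en-3-ones into 3-bromo-3,5-dienes) should replace the C10 oxygen by bromine with loss of the γ-hydrogen at C7, so that both C7 epimers converge on one bromodiene.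

Step 13
Reactants: 21 the silyl ether of step 12
Product: 22 (2S,3S,5S,6R)-2,10-dibromo-3-chloro-3,7,11,11-tetramethylspiro[5.5]undeca-7,9-dien-5-ol (target, locants as in the plan)
Conditions: HF·pyridine, pyridine, THF, 0 °C → rt
Reagents that add atoms: none
Why: Buffered fluoride desilylation should free the hindered axial C5 alcohol without base, so that neither alkyl halide nor the bromodiene is put at risk.

**Compound list**

1 | 3-ethoxy-2-methylcyclohex-2-en-1-one | CCOC1=C(C)C(=O)CCC1 | starting material
2 | lithium 5-ethoxy-6-methylcyclohexa-1,5-dien-1-olate | CCOC1=C(C)C(O[Li])=CCC1 | intermediate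
3 | 3-ethoxy-2,6-dimethylcyclohex-2-en-1-one (racemic) | CCOC1=C(C)C(=O)C(C)CC1 | intermediate
4 | vinylmagnesium bromide | C=C[Mg]Br | starting material
5 | bromomagnesium 3-ethoxy-2,6-dimethyl-1-vinylcyclohex-2-en-1-olate | CCOC1=C(C)C(O[Mg]Br)(C=C)C(C)CC1 | intermediate
6 | 2,4-dimethyl-3-vinylcyclohex-2-en-1-one (racemic) | O=C1CCC(C)C(C=C)=C1C | intermediate
7 | 2,6-dimethyl-3-oxocyclohex-1-ene-1-carbaldehyde (racemic) | O=CC1=C(C)C(=O)CCC1C | intermediate
8 | allenylboronic acid pinacol ester | C=C=CB1OC(C)(C)C(C)(C)O1 | starting material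
9 | 3-[(1S)-1-hydroxybut-3-yn-1-yl]-2,4-dimethylcyclohex-2-en-1-one (C4 epimers) | C#CC[C@H](O)C1=C(C)C(=O)CCC1C | intermediate
10 | 3-[(1S)-1-(tert-butyldimethylsilyloxy)but-3-yn-1-yl]-2,4-dimethylcyclohex-2-en-1-one | C#CC[C@H](O[Si](C)(C)C(C)(C)C)C1=C(C)C(=O)CCC1C | intermediate
11 | (1R)-3-[(1S)-1-(tert-butyldimethylsilyloxy)but-3-yn-1-yl]-2,4-dimethylcyclohex-2-en-1-ol | C#CC[C@H](O[Si](C)(C)C(C)(C)C)C1=C(C)[C@H](O)CCC1C | intermediate
12 | E alkenyl(dimethyl)alane from 11, ring oxygen as dimethylaluminium alkoxide | C[Al](C)/C=C(C)/C[C@H](O[Si](C)(C)C(C)(C)C)C1=C(C)[C@H](O[Al](C)C)CCC1C | intermediate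
13 | (1R)-3-[(1S,3E)-4-bromo-1-(tert-butyldimethylsilyloxy)-3-methylbut-3-en-1-yl]-2,4-dimethylcyclohex-2-en-1-ol | Br/C=C(C)/C[C@H](O[Si](C)(C)C(C)(C)C)C1=C(C)[C@H](O)CCC1C | intermediate
14 | (1S,2R,6R)-6-[(1S,3E)-4-bromo-1-(tert-butyldimethylsilyloxy)-3-methylbut-3-en-1-yl]-1,5-dimethylbicyclo[4.1.0]heptan-2-ol | O[C@@H]1CCC(C)[C@@]2(C[C@]12C)[C@@H](O[Si](C)(C)C(C)(C)C)C/C(C)=C/Br | intermediate
15 | (1S,6R)-6-[(1S,3E)-4-bromo-1-(tert-butyldimethylsilyloxy)-3-methylbut-3-en-1-yl]-1,5-dimethylbicyclo[4.1.0]heptan-2-one | O=C1CCC(C)[C@@]2(C[C@]12C)[C@@H](O[Si](C)(C)C(C)(C)C)C/C(C)=C/Br | intermediate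
16 | (1S,6R)-6-[(1S,3E)-4-bromo-1-(tert-butyldimethylsilyloxy)-3-methylbut-3-en-1-yl]-1,5-dimethylbicyclo[4.1.0]hept-3-en-2-one | O=C1C=CC(C)[C@@]2(C[C@]12C)[C@@H](O[Si](C)(C)C(C)(C)C)C/C(C)=C/Br | intermediate
17 | trichlorotitanium C10,C11-dienolate of 18 | Cl[Ti](Cl)(Cl)OC1=C(C)[C@]2(C(C)C=C1)C[C@H](Br)[C@@](C)(Cl)C[C@@H]2O[Si](C)(C)C(C)(C)C | intermediate
18 | (2S,3S,5S,6R)-2-bromo-5-(tert-butyldimethylsilyloxy)-3-chloro-3,7,11-trimethylspiro[5.5]undec-8-en-10-one (C7 and C11 epimers) | O=C1C=CC(C)[C@@]2(C1C)C[C@H](Br)[C@@](C)(Cl)C[C@@H]2O[Si](C)(C)C(C)(C)C | intermediate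
19 | lithium C10,C11-dienolate of 18 | [Li]OC1=C(C)[C@]2(C(C)C=C1)C[C@H](Br)[C@@](C)(Cl)C[C@@H]2O[Si](C)(C)C(C)(C)C | intermediate
20 | (2S,3S,5S,6R)-2-bromo-5-(tert-butyldimethylsilyloxy)-3-chloro-3,7,11,11-tetramethylspiro[5.5]undec-8-en-10-one (C7 epimers) | O=C1C=CC(C)[C@@]2(C1(C)C)C[C@H](Br)[C@@](C)(Cl)C[C@@H]2O[Si](C)(C)C(C)(C)C | intermediate
21 | (2S,3S,5S,6R)-2,10-dibromo-5-(tert-butyldimethylsilyloxy)-3-chloro-3,7,11,11-tetramethylspiro[5.5]undeca-7,9-diene | CC1=CC=C(Br)C(C)(C)[C@@]12C[C@H](Br)[C@@](C)(Cl)C[C@@H]2O[Si](C)(C)C(C)(C)C | intermediate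
22 | (2S,3S,5S,6R)-2,10-dibromo-3-chloro-3,7,11,11-tetramethylspiro[5.5]undeca-7,9-dien-5-ol | CC1=CC=C(Br)C(C)(C)[C@@]12C[C@H](Br)[C@@](C)(Cl)C[C@@H]2O | target

**Summary**

Total step count: 13. Longest linear sequence: 13 steps (from 1).

Steps most likely to fail:

Step 10. The deactivated bromoalkene may be too slow a π-nucleophile, so that chloride opens the activated cyclopropane, or the C5 ether ionizes, before ring B closes.

Step 11. Deprotonation and quaternization of the hindered methine next to the spiro centre may be slow, so that O-methylation, γ-deprotonation or base-induced loss of hydrogen halide from ring B takes over. Fallback, setting out from 18 and returning at 20: TMSOTf/Et3N gives the cross-conjugated trimethylsilyl dienol ether F1. Et2Zn/CH2I2 cyclopropanates its electron-rich C10=C11 bond to the siloxycyclopropane F2. TsOH in MeOH opens the three-membered ring at the methylene, which becomes the second C11 methyl, and the product is 20.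

Step 12. Bromide may fail to add at the hindered C10, or the acid released may add to the diene, strip the silyl ether or ionize the tertiary chloride. Fallback, setting out from 20 and returning at 21: KN(SiMe3)2/PhNTf2 (γ-deprotonation at C7, O-sulfonylation) gives the dienyl triflate F3. Pd(PPh3)4, Me3SnSnMe3 and LiCl in THF give the dienylstannane F4. NBS at −78 °C replaces tin by bromine at C10 and the product is 21.

**Further compounds**

F1 | step 11 | trimethylsilyl C10,C11-dienol ether of 18 | C[Si](C)(C)OC1=C(C)[C@]2(C(C)C=C1)C[C@H](Br)[C@@](C)(Cl)C[C@@H]2O[Si](C)(C)C(C)(C)C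
F2 | step 11 | siloxycyclopropane from F1 (methylene across C10–C11) | C[Si](C)(C)OC12CC1(C)[C@]3(C(C)C=C2)C[C@H](Br)[C@@](C)(Cl)C[C@@H]3O[Si](C)(C)C(C)(C)C
F3 | step 12 | C10 dienyl triflate of 20 | CC1=CC=C(OS(=O)(=O)C(F)(F)F)C(C)(C)[C@@]12C[C@H](Br)[C@@](C)(Cl)C[C@@H]2O[Si](C)(C)C(C)(C)C
F4 | step 12 | C10 trimethylstannyl diene | CC1=CC=C([Sn](C)(C)C)C(C)(C)[C@@]12C[C@H](Br)[C@@](C)(Cl)C[C@@H]2O[Si](C)(C)C(C)(C)C
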